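Numbering (daucane): ring A (five-membered) = C1 (quaternary, CH3), C2 (OAc), C3, C4 (OH, i-Pr), C5 (H). Ring B (seven-membered) = C1, C5, C6 (O-angeloyl), C7 (CH2), C8 (CH3) and C9 (epoxide), C10 (OAc). β is the face of the C1 methyl group.
Retrosynthesis: the three esters and the epoxide oxygen come off first, back to the C8=C9 enone with C10=O. Ring B is then cut at C6–C7 and C8–C9, which releases C7–C8(CH3) as 2-methoxypropene and leaves ring A with C6 as an aldehyde and C10–C9 as an enol ether.
Enabling feature: ring B carries oxygen on the alternate atoms C6, C8 and C10, so the chain C6(+)–C7(−)–C8(+)–C9(−)–C10(+) is polarity-consonant. An acetone enol ether can therefore act as nucleophile at C7 and then, as its oxocarbenium ion, as electrophile at C8 in one Lewis acid event.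
Forward order: ring A is built on (S)-4-silyloxycyclopentenone (two cuprate additions, one aldol trap, one Grignard addition). Ring B is closed by the (5+2) annulation, followed by enone formation, acylation, ketone reduction and epoxidation.
Stereochemistry: C2 comes from the starting material. C1, C5 and C4 follow by relay, each new group entering anti to its neighbour. C6 is set by a titanium chelate with the C4 oxygen, C10 by the CBS catalyst, and C8/C9 by hydroxyl-directed epoxidation.

Key step: step 8

Assumption: both enantiomers of 4-(tert-butyldimethylsilyloxy)cyclopent-2-en-1-one are articles of commerce, and the (S)-enantiomer is used.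
Remark: 12 and 13 are mixtures of C8 epimers that converge in step 9, so C8 is left undefined in their SMILES. TBS = tert-butyldimethylsilyl, TES = triethylsilyl, TMS = trimethylsilyl, DTBMP = 2,6-di-tert-butyl-4-methylpyridine.

Step 1
Reactants: 1 (S)-4-(tert-butyldimethylsilyloxy)cyclopent-2-en-1-one
Product: 3 (3S,4S)-4-(TBS-oxy)-3-(1-ethoxyvinyl)-1-(trimethylsilyloxy)cyclopent-1-ene, via lithium enolate 2 (not isolated)
Conditions: ethyl vinyl ether, t-BuLi, THF, −78 to 0 °C; CuBr·SMe2, −78 °C; 1, TMSCl, −78 °C; Et3N, aq NaHCO3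
Reagents that add atoms: lithium bis(1-ethoxyvinyl)cuprate [Li+].C=C(OCC)[Cu-]C(=C)OCC; chlorotrimethylsilane C[Si](C)(C)Cl
Why: Conjugate addition of a lithium di(α-alkoxyvinyl)cuprate (acetyl anion equivalent) occurs anti to the C2 silyloxy group, and TMSCl fixes the enolate regiospecifically as the C4=C5 silyl enol ether needed for step 2, where the C1 centre formed here is erased.

Step 2
Reactants: 3 (3S,4S)-4-(TBS-oxy)-3-(1-ethoxyvinyl)-1-(trimethylsilyloxy)cyclopent-1-ene
Product: 4 (S)-4-(TBS-oxy)-3-(1-ethoxyvinyl)cyclopent-2-en-1-one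
Conditions: Pd(OAc)2 (1.05 equiv), 2,6-lutidine, MeCN, 23 °C
Reagents that add atoms: none
Why: Saegusa–Ito oxidation, in which the silyl enol ether transmetallates to divalent palladium much faster than the alkyl enol ether, β-hydride elimination of C1–H restores the enone with the C10–C9 unit now on C1, and the lutidine keeps the medium non-acidic.

Step 3
Reactants: 4 (S)-4-(TBS-oxy)-3-(1-ethoxyvinyl)cyclopent-2-en-1-one
Product: 6 (2S,3R,4S)-4-(TBS-oxy)-3-(1-ethoxyvinyl)-2-(hydroxymethyl)-3-methylcyclopentan-1-one, via lithium enolate 5 (not isolated)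
Conditions: Me2CuLi (from MeLi, CuI), Et2O, −78 °C; CH2O (gas), −78 °C; aq NH4Cl/NH3
Reagents that add atoms: lithium dimethylcuprate [Li+].C[Cu-]C; formaldehyde C=O
Why: Tandem cuprate 1,4-addition/aldol trapping delivers methyl to C1 anti to the C2 silyloxy group (quaternary centre, CH3 β), 1,6-addition being disfavoured because the oxygen-bearing vinyl group is electron-rich at C9 and twisted out of conjugation, and formaldehyde then enters the C5 enolate anti to the bulkier ethoxyvinyl group, which is also the more stable C5 configuration.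

Step 4
Reactants: 6 (2S,3R,4S)-4-(TBS-oxy)-3-(1-ethoxyvinyl)-2-(hydroxymethyl)-3-methylcyclopentan-1-one
Product: 7 (2S,3R,4S)-4-(TBS-oxy)-3-(1-ethoxyvinyl)-3-methyl-2-(triethylsilyloxymethyl)cyclopentan-1-one
Conditions: TESCl, imidazole, CH2Cl2, 0 °C
Reagents that add atoms: chlorotriethylsilane CC[Si](Cl)(CC)CC
Why: Standard silylation of the primary alcohol blocks retro-aldol cleavage and dehydration of the β-hydroxy ketone and touches no stereocentre.

Step 5
Reactants: 7 (2S,3R,4S)-4-(TBS-oxy)-3-(1-ethoxyvinyl)-3-methyl-2-(triethylsilyloxymethyl)cyclopentan-1-one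
Product: 8 (1R,2S,3R,4S)-4-(TBS-oxy)-3-(1-ethoxyvinyl)-3-methyl-1-isopropyl-2-(triethylsilyloxymethyl)cyclopentan-1-ol
Conditions: i-PrMgCl, LaCl3·2LiCl, THF, −78 to 0 °C; aq NH4Cl
Reagents that add atoms: isopropylmagnesium chloride CC(C)[Mg]Cl
Why: Lanthanide-assisted Grignard 1,2-addition suppresses enolisation, β-elimination and β-hydride reduction, and the nucleophile approaches the cyclopentanone anti to the adjacent C5 side chain (α face), which gives the 4β-hydroxy-4α-isopropyl centre.

Step 6
Reactants: 8 (1R,2S,3R,4S)-4-(TBS-oxy)-3-(1-ethoxyvinyl)-3-methyl-1-isopropyl-2-(triethylsilyloxymethyl)cyclopentan-1-ol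
Product: 9 (1R,2S,3R,4S)-4-(TBS-oxy)-3-(1-ethoxyvinyl)-2-(hydroxymethyl)-3-methyl-1-isopropylcyclopentan-1-ol
Conditions: TBAF (1.05 equiv), THF, −20 °C
Reagents that add atoms: none
Why: Fluoride cleaves the unhindered primary triethylsilyl ether far faster than the neopentyl secondary TBS ether, and the basic medium is harmless to the acid-labile enol ether.

Step 7
Reactants: 9 (1R,2S,3R,4S)-4-(TBS-oxy)-3-(1-ethoxyvinyl)-2-(hydroxymethyl)-3-methyl-1-isopropylcyclopentan-1-ol
Product: 10 (1R,2R,3S,5R)-3-(TBS-oxy)-2-(1-ethoxyvinyl)-5-hydroxy-2-methyl-5-isopropylcyclopentane-1-carbaldehyde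
Conditions: Dess–Martin periodinane, pyridine, CH2Cl2, 0 °C
Reagents that add atoms: none
Why: Pyridine-buffered Dess–Martin oxidation converts the primary alcohol into the aldehyde without touching the tertiary alcohol or the enol ether, and C5 already has its more stable configuration (formyl trans to both the C10 unit and the isopropyl group).

Step 8
Reactants: 10 (1R,2R,3S,5R)-3-(TBS-oxy)-2-(1-ethoxyvinyl)-5-hydroxy-2-methyl-5-isopropylcyclopentane-1-carbaldehyde
Product: 13 2α-(TBS-oxy)-4β,6α-dihydroxy-8-methoxy-trans-daucan-10-one (C8 epimers), via oxocarbenium titanate 11 (not isolated), via ring-closed oxocarbenium ion 12 (not isolated)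
Conditions: TiCl4 (1.2 equiv), DTBMP, CH2Cl2 (0.005 M), −78 °C; 2-methoxypropene (1.2 equiv, syringe pump), −78 to −40 °C; aq NaHCO3
Reagents that add atoms: 2-methoxypropene C=C(C)OC; water O
Why: Proposed new method: TiCl4 turns the C4 hydroxyl into a trichlorotitanium alkoxide that chelates the C6 aldehyde, the CH2 terminus of 2-methoxypropene adds to C6 (Mukaiyama-type aldol addition of an alkyl enol ether, C6–C7 bond), and the O-methyl oxocarbenium ion 11 so formed at C8, which unlike a silyloxocarbenium ion cannot collapse to a ketone, is captured by the CH2 terminus C9 of the internal ethyl enol ether (C8–C9 bond) to give ion 12, which is hydrolysed to the C10 ketone on work-up. The closest known reaction types are the Mukaiyama aldol–Prins cascade, where the same kind of ion is trapped by a tethered alkene, and the Lewis acid mediated aldol addition of enol ethers to acetals; what is new is that the trap sits on the aldehyde partner, so the enol ether is stitched in as a two-carbon unit and a carbocycle results. Ring B (seven-membered) closes in the 7-(enolendo)-exo-trig mode, helped by the quaternary C1 and by the trans arrangement of the two arms on ring A. C6 is controlled by the six-membered titanium chelate, in which the carbonyl face turned toward the C1 methyl group is blocked and the nucleophile enters next to C5–H to give the 4,6-anti (6α) alcohol, whereas C8 is not controlled and is erased in step 9. The step needs the external enol ether to reach the aldehyde before the internal one, which is secured because direct C9–C6 closure would be a disfavoured 5-(enolendo)-exo-trig process leading to a strained trans-fused bicyclo[3.3.0]octane and because the neopentyl internal enol ether is slow in intermolecular attack at high dilution. Slow addition of about one equivalent of 2-methoxypropene limits its oligomerisation, chloride capture of 11 or proton loss from it is reversible under the conditions, and the hindered pyridine removes the HCl that would destroy both enol ethers.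

Step 9
Reactants: 13 2α-(TBS-oxy)-4β,6α-dihydroxy-8-methoxy-trans-daucan-10-one (C8 epimers)
Product: 14 2α-(TBS-oxy)-4β,6α-dihydroxy-trans-dauc-8-en-10-one
Conditions: DBU, toluene, 60 °C
Reagents that add atoms: none
Why: E1cB elimination of methanol from the β-methoxy ketone, in which C10 can enolise only toward C9 because C1 is quaternary, so only the C8=C9 enone can form and both C8 epimers converge.

Step 10
Reactants: 14 2α-(TBS-oxy)-4β,6α-dihydroxy-trans-dauc-8-en-10-one
Product: 15 6α-angeloyloxy-2α-(TBS-oxy)-4β-hydroxy-trans-dauc-8-en-10-one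
Conditions: angelic acid, 2,4,6-trichlorobenzoyl chloride, Et3N, toluene, 23 °C; then 14, 80 °C
Reagents that add atoms: angelic acid C/C=C(/C)C(=O)O
Why: Yamaguchi-type esterification through the mixed anhydride without nucleophilic catalyst transfers the angeloyl group without Z to E isomerisation, and only the secondary C6 hydroxyl reacts because the tertiary C4 hydroxyl is inert.

Step 11
Reactants: 15 6α-angeloyloxy-2α-(TBS-oxy)-4β-hydroxy-trans-dauc-8-en-10-one
Product: 16 6α-angeloyloxy-2α,4β-dihydroxy-trans-dauc-8-en-10-one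
Conditions: HF·pyridine, pyridine, THF, 0 to 23 °C
Reagents that add atoms: none
Why: Acidic fluoride removes the hindered secondary TBS ether, while the enone, the angelate and the tertiary alcohol are stable to it.

Step 12
Reactants: 16 6α-angeloyloxy-2α,4β-dihydroxy-trans-dauc-8-en-10-one
Product: 17 6α-angeloyloxy-trans-dauc-8-ene-2α,4β,10α-triol
Conditions: (S)-2-methyl-CBS-oxazaborolidine, catecholborane, toluene, −60 °C; aq NaOH work-up at 0 °C
Reagents that add atoms: none
Why: In the Corey–Bakshi–Shibata reduction the catalyst distinguishes the quaternary C1 flank (large) from the C9 vinyl CH flank (small) and delivers hydride to the β face in 1,2-fashion to give the 10α-alcohol, and catecholborane leaves the angelate and the trisubstituted alkene alone.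

Step 13
Reactants: 17 6α-angeloyloxy-trans-dauc-8-ene-2α,4β,10α-triol
Product: 18 6α-angeloyloxy-8α,9α-epoxy-trans-daucane-2α,4β,10α-triol
Conditions: VO(acac)2 (cat.), t-BuOOH, CH2Cl2, 0 °C
Reagents that add atoms: tert-butyl hydroperoxide CC(C)(C)OO
Why: In the vanadium-catalysed hydroxyl-directed epoxidation the allylic 10α-hydroxyl delivers oxygen to the same (α) face of C8=C9, a syn selectivity that is reliable for cyclohept-2-enols, and the electron-poor angelate alkene is not attacked.

Step 14
Reactants: 18 6α-angeloyloxy-8α,9α-epoxy-trans-daucane-2α,4β,10α-triol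
Product: 19 2α,10α-diacetoxy-6α-angeloyloxy-8α,9α-epoxy-trans-daucan-4β-ol (target)
Conditions: Ac2O, pyridine, DMAP (cat.), CH2Cl2, 0 to 23 °C
Reagents that add atoms: acetic anhydride CC(=O)OC(C)=O
Why: Acetylation takes place at the two secondary alcohols C2 and C10, the hindered tertiary C4 hydroxyl is not acylated under these conditions, and no stereocentre is affected.

Compound list
1 | (S)-4-(tert-butyldimethylsilyloxy)cyclopent-2-en-1-one | O=C1C[C@H](O[Si](C)(C)C(C)(C)C)C=C1 | starting material
2 | lithium enolate of the ethoxyvinyl 1,4-adduct (not isolated) | [Li+].C=C(OCC)[C@@H]1[C@@H](O[Si](C)(C)C(C)(C)C)CC([O-])=C1 | intermediate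
3 | (3S,4S)-4-(TBS-oxy)-3-(1-ethoxyvinyl)-1-(trimethylsilyloxy)cyclopent-1-ene | C=C(OCC)[C@@H]1[C@@H](O[Si](C)(C)C(C)(C)C)CC(O[Si](C)(C)C)=C1 | intermediate
4 | (S)-4-(TBS-oxy)-3-(1-ethoxyvinyl)cyclopent-2-en-1-one | C=C(OCC)C1=CC(=O)C[C@@H]1O[Si](C)(C)C(C)(C)C | intermediate
5 | lithium enolate of the methyl 1,4-adduct (not isolated) | [Li+].C=C(OCC)[C@@]1(C)[C@@H](O[Si](C)(C)C(C)(C)C)CC([O-])=C1 | intermediate
6 | (2S,3R,4S)-4-(TBS-oxy)-3-(1-ethoxyvinyl)-2-(hydroxymethyl)-3-methylcyclopentan-1-one | C=C(OCC)[C@@]1(C)[C@@H](O[Si](C)(C)C(C)(C)C)CC(=O)[C@@H]1CO | intermediate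
7 | (2S,3R,4S)-4-(TBS-oxy)-3-(1-ethoxyvinyl)-3-methyl-2-(triethylsilyloxymethyl)cyclopentan-1-one | C=C(OCC)[C@@]1(C)[C@@H](O[Si](C)(C)C(C)(C)C)CC(=O)[C@@H]1CO[Si](CC)(CC)CC | intermediate
8 | (1R,2S,3R,4S)-4-(TBS-oxy)-3-(1-ethoxyvinyl)-3-methyl-1-isopropyl-2-(triethylsilyloxymethyl)cyclopentan-1-ol | C=C(OCC)[C@@]1(C)[C@@H](O[Si](C)(C)C(C)(C)C)C[C@@](O)(C(C)C)[C@@H]1CO[Si](CC)(CC)CC | intermediate
9 | (1R,2S,3R,4S)-4-(TBS-oxy)-3-(1-ethoxyvinyl)-2-(hydroxymethyl)-3-methyl-1-isopropylcyclopentan-1-ol | C=C(OCC)[C@@]1(C)[C@@H](O[Si](C)(C)C(C)(C)C)C[C@@](O)(C(C)C)[C@@H]1CO | intermediate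
10 | (1R,2R,3S,5R)-3-(TBS-oxy)-2-(1-ethoxyvinyl)-5-hydroxy-2-methyl-5-isopropylcyclopentane-1-carbaldehyde | C=C(OCC)[C@@]1(C)[C@@H](O[Si](C)(C)C(C)(C)C)C[C@@](O)(C(C)C)[C@@H]1C=O | intermediate
11 | C8 O-methyl oxocarbenium ion, C4/C6 trichlorotitanate chelate, 6S (not isolated) | C=C(OCC)[C@@]1(C)[C@@H](O[Si](C)(C)C(C)(C)C)C[C@]2(C(C)C)O[Ti-](Cl)(Cl)(Cl)O[C@@H](CC(C)=[O+]C)[C@H]12 | intermediate
12 | ring-closed C10 O-ethyl oxocarbenium ion, titanate chelate (not isolated) | CC[O+]=C1CC(C)(OC)C[C@@H]2O[Ti-](Cl)(Cl)(Cl)O[C@@]3(C(C)C)C[C@H](O[Si](C)(C)C(C)(C)C)[C@@]1(C)[C@@H]23 | intermediate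
13 | 2α-(TBS-oxy)-4β,6α-dihydroxy-8-methoxy-trans-daucan-10-one (C8 epimers) | O[C@H]1CC(C)(OC)CC(=O)[C@@]2(C)[C@@H](O[Si](C)(C)C(C)(C)C)C[C@@](O)(C(C)C)[C@H]12 | intermediate
14 | 2α-(TBS-oxy)-4β,6α-dihydroxy-trans-dauc-8-en-10-one | O[C@H]1CC(C)=CC(=O)[C@@]2(C)[C@@H](O[Si](C)(C)C(C)(C)C)C[C@@](O)(C(C)C)[C@H]12 | intermediate
15 | 6α-angeloyloxy-2α-(TBS-oxy)-4β-hydroxy-trans-dauc-8-en-10-one | C/C=C(/C)C(=O)O[C@H]1CC(C)=CC(=O)[C@@]2(C)[C@@H](O[Si](C)(C)C(C)(C)C)C[C@@](O)(C(C)C)[C@H]12 | intermediate
16 | 6α-angeloyloxy-2α,4β-dihydroxy-trans-dauc-8-en-10-one | C/C=C(/C)C(=O)O[C@H]1CC(C)=CC(=O)[C@@]2(C)[C@@H](O)C[C@@](O)(C(C)C)[C@H]12 | intermediate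
17 | 6α-angeloyloxy-trans-dauc-8-ene-2α,4β,10α-triol | C/C=C(/C)C(=O)O[C@H]1CC(C)=C[C@@H](O)[C@@]2(C)[C@@H](O)C[C@@](O)(C(C)C)[C@H]12 | intermediate
18 | 6α-angeloyloxy-8α,9α-epoxy-trans-daucane-2α,4β,10α-triol | C/C=C(/C)C(=O)O[C@H]1C[C@@]2(C)O[C@H]2[C@@H](O)[C@@]2(C)[C@@H](O)C[C@@](O)(C(C)C)[C@H]12 | intermediate
19 | 2α,10α-diacetoxy-6α-angeloyloxy-8α,9α-epoxy-trans-daucan-4β-ol | C/C=C(/C)C(=O)O[C@H]1C[C@@]2(C)O[C@H]2[C@@H](OC(C)=O)[C@@]2(C)[C@@H](OC(C)=O)C[C@@](O)(C(C)C)[C@H]12 | target

Total step count: 14. Longest linear sequence: 14.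

Steps most likely to fail

Step 8 (Proposed new method). The oxocarbenium ion may be intercepted by more 2-methoxypropene, or may lose a proton irreversibly, before the seven-membered ring closes. Incomplete chelation may also erode the facial selectivity at C6. The fallback uses known chemistry, sets out from 10 and forms the two bonds one after the other. Chelation-controlled addition of methallylmagnesium chloride (THF, −78 °C, magnesium alkoxide of the C4 hydroxyl) gives the homoallylic alcohol F1. A Mannich reaction of its enol ether with dimethylmethyleneammonium iodide, followed by aqueous work-up, gives the β-dimethylamino ketone F2. Quaternisation with MeI and elimination with NaHCO3 gives the vinyl ketone F3. Ring-closing metathesis with the second-generation Hoveyda–Grubbs catalyst (toluene, 80 °C) closes C8=C9 and comes back to the route at 14.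

Step 3. The cuprate may add in 1,6-fashion at C9. Alternatively, the enolate may undergo proton transfer toward C3 and lose silanolate before formaldehyde arrives. The fallback sets out from 4 and interrupts the extended conjugation first.
- PPTS-catalysed addition of ethanol to the enol ether gives the diethyl ketal enone F4.
- Cuprate addition with formaldehyde trapping gives the ketal hydroxymethyl ketone F5.
- TESCl/imidazole gives the ketal TES ether F6.
- i-PrMgCl/LaCl3·2LiCl gives the ketal tertiary alcohol F7.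
- TMSOTf/i-Pr2NEt eliminates ethanol from the ketal and silylates the tertiary alcohol, giving the bis-silylated enol ether F8.
- TBAF removes the TES and TMS groups and comes back to the route at 9.

Step 12. The intrinsic preference of the ketone for hydride attack anti to the C1 methyl group may oppose the catalyst and lower the facial selectivity, and the hindered ketone may react sluggishly. The fallback sets out from 16 and replaces reagent control by substrate direction. In a Narasaka–Prasad reduction (Et2BOMe, NaBH4, THF/MeOH, −78 °C) boron chelates the C2 hydroxyl and the C10 ketone, and external hydride gives the 2,10-syn diol. This comes back to the route at 17 and makes no new compound (F0).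

Further compounds
F1 | step 8 | homoallylic alcohol (methallyl adduct of 10, 6S) | C=C(OCC)[C@@]1(C)[C@@H](O[Si](C)(C)C(C)(C)C)C[C@@](O)(C(C)C)[C@@H]1[C@@H](O)CC(C)=C
F2 | step 8 | β-dimethylamino ketone (Mannich base at C9) | CN(C)CCC(=O)[C@@]1(C)[C@@H](O[Si](C)(C)C(C)(C)C)C[C@@](O)(C(C)C)[C@@H]1[C@@H](O)CC(C)=C
F3 | step 8 | vinyl ketone (C10 acryloyl, C6 methallyl carbinol) | C=CC(=O)[C@@]1(C)[C@@H](O[Si](C)(C)C(C)(C)C)C[C@@](O)(C(C)C)[C@@H]1[C@@H](O)CC(C)=C
F4 | step 3 | diethyl ketal enone, (S)-4-(TBS-oxy)-3-(1,1-diethoxyethyl)cyclopent-2-en-1-one | CCOC(C)(OCC)C1=CC(=O)C[C@@H]1O[Si](C)(C)C(C)(C)C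
F5 | step 3 | ketal hydroxymethyl ketone | CCOC(C)(OCC)[C@@]1(C)[C@@H](O[Si](C)(C)C(C)(C)C)CC(=O)[C@@H]1CO
F6 | step 3 | ketal TES ether | CCOC(C)(OCC)[C@@]1(C)[C@@H](O[Si](C)(C)C(C)(C)C)CC(=O)[C@@H]1CO[Si](CC)(CC)CC
F7 | step 3 | ketal tertiary alcohol | CCOC(C)(OCC)[C@@]1(C)[C@@H](O[Si](C)(C)C(C)(C)C)C[C@@](O)(C(C)C)[C@@H]1CO[Si](CC)(CC)CC
F8 | step 3 | bis-silylated enol ether (C4 O-TMS, C6 O-TES) | C=C(OCC)[C@@]1(C)[C@@H](O[Si](C)(C)C(C)(C)C)C[C@@](O[Si](C)(C)C)(C(C)C)[C@@H]1CO[Si](CC)(CC)CC
F0 | step 12 | none | none
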